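**Plan**

1. Retrosynthetic cuts (eremophilane locants: ring A = C1–C5 + C10, ring B = C5–C10, ester O on C3, methyls C15 on C4 and C14 on C5, isopropylidene C11–C13 on C7, ketone C8): the ester C–O bond; in ring A C2=C3 (metathesis, followed by an allylic oxygen shift to C3–O/C1=C2), C10–C1 (allyl addition with 1,3-transposition of oxygen from C10 to C8) and C4–C5 (Claisen); in ring B the bonds C8–C9 and C6–C7.
2. Enabling feature: the C8 oxygen of ring B can be traced back by one allylic shift to C10. C5=C10 is then an enol double bond flanked by the methylenes C6 and C9, so ring B is the Diels–Alder adduct of 3-methyl-2-silyloxybuta-1,3-diene (C9, C10, C5, C6, C14) and methyl acrylate (C8, C7, ester carbon = C11).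
3. Forward order: ring B first (step 2); C12/C13 by MeMgBr; C4 and the quaternary C5 by a ketal Claisen rearrangement; C1/C2 by allyl Grignard addition and chromate transposition; ring A by ring-closing metathesis; one base step then gives C3–OH and both conjugated C=C bonds; esterification last.
4. Stereochemistry: C4 and C5 come from (2R,3E)-pent-3-en-2-ol (CBS reduction) by chirality transfer through a chair Claisen transition state. C3 comes from bromonium formation on the face opposite the two methyl groups and closure to the epoxide on their face. The side-chain centre comes from (S)-2-methylbutan-1-ol.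

Key step: step 2

Remark: 4 is racemic at C7, so 6, 7 and 12–18 are mixtures of C7 epimers (6 and 7 also at C5, 14 also at C10); all these centres are trigonal by compound 20, so the mixtures converge.

**Route**

Step 1
Reactants: 1 3-methylbut-3-en-2-one
Product: 2 tert-butyldimethyl[(3-methylbuta-1,3-dien-2-yl)oxy]silane
Conditions: TBSOTf, Et3N, CH2Cl2, 0 °C
Reagents that add atoms: tert-butyldimethylsilyl trifluoromethanesulfonate, CC(C)(C)[Si](C)(C)OS(=O)(=O)C(F)(F)F
Why: Soft enolization of the only enolizable position (the ketone methyl group) by silyl triflate and amine should give the 2-silyloxy diene; no stereocentre is formed.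

Step 2
Reactants: 2 tert-butyldimethyl[(3-methylbuta-1,3-dien-2-yl)oxy]silane; 3 methyl prop-2-enoate
Product: 4 methyl 4-[(tert-butyldimethylsilyl)oxy]-3-methylcyclohex-3-ene-1-carboxylate (racemic)
Conditions: 3 (3 equiv), BHT (cat.), toluene, 110 °C, sealed tube
Reagents that add atoms: none
Why: A concerted, asynchronous normal-electron-demand [4+2] cycloaddition (Diels–Alder reaction of a 2-silyloxybuta-1,3-diene with an acrylate is the closest known type) should form C9–C8 and C6–C7 in one transition state. Ring B is closed by suprafacial addition of the dienophile across the diene termini C9 and C6, both σ bonds forming together. The one new stereocentre, C7, is not controlled and need not be, since it becomes trigonal in step 12. The selectivity that matters is regiochemical (ester "para" to the silyloxy carbon C10): the silyloxy group puts the largest HOMO coefficient on C9, which bonds to the acrylate β-carbon C8, and this should outweigh the weaker opposite bias of the C14 methyl group. Forming C6–C7 while C5 is still trigonal avoids any later bond formation at a neopentyl carbon, and the adduct carries the C5=C10 enol double bond and the C11 carbonyl where the next steps need them.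

Step 3
Reactants: 4 methyl 4-[(tert-butyldimethylsilyl)oxy]-3-methylcyclohex-3-ene-1-carboxylate
Product: 6 4-(2-hydroxypropan-2-yl)-2-methylcyclohexan-1-one (stereoisomer mixture), via silyl enol ether alcohol 5 (not isolated)
Conditions: MeMgBr (2.5 equiv), THF, 0 to 23 °C; then 1 M HCl (aq), 23 °C
Reagents that add atoms: methylmagnesium bromide, C[Mg]Br
Why: Double Grignard addition to the ester should build C11 with C12 and C13 while the silyl enol ether masks the C10 ketone, and the acidic work-up then hydrolyses the enol ether (C5 is protonated without control, which does not matter because C5 is re-enolized in step 6).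

Step 4
Reactants: 6 4-(2-hydroxypropan-2-yl)-2-methylcyclohexan-1-one
Product: 7 2-(3-methyl-4-oxocyclohexyl)propan-2-yl acetate (stereoisomer mixture)
Conditions: Ac2O, Et3N, DMAP (cat.), CH2Cl2, 23 to 40 °C
Reagents that add atoms: acetic anhydride, CC(=O)OC(C)=O
Why: DMAP-catalysed acetylation of the tertiary alcohol protects it through the acidic and oxidative steps and installs the leaving group for the later E1cB formation of C7=C11.

Step 5
Reactants: 8 (3E)-pent-3-en-2-one
Product: 9 (2R,3E)-pent-3-en-2-ol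
Conditions: (S)-2-methyl-CBS-oxazaborolidine (10 mol %), catecholborane, toluene, −78 °C; MeOH, then aq NaOH work-up
Reagents that add atoms: none
Why: Corey–Bakshi–Shibata reduction with the propenyl group as the larger ketone substituent should deliver hydride 1,2 from the face that gives the (R)-allylic alcohol with the (S)-catalyst.

Step 6
Reactants: 7 2-(3-methyl-4-oxocyclohexyl)propan-2-yl acetate; 9 (2R,3E)-pent-3-en-2-ol
Product: 12 2-{(3R)-3-methyl-4-oxo-3-[(2S,3E)-pent-3-en-2-yl]cyclohexyl}propan-2-yl acetate (C7 epimers), via dimethyl ketal 10 (not isolated), via allyl enol ether 11 (not isolated)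
Conditions: HC(OMe)3, MeOH, TsOH·H2O (cat.), 23 °C, evaporation; then 9 (2 equiv), EtCO2H (cat.), toluene, 110 °C with removal of MeOH, then xylene, 140 °C
Reagents that add atoms: none
Why: In this ketal Claisen rearrangement, exchange of one methoxy group for 9 and loss of methanol should give the more substituted (C5=C10) enol ether 11, whose [3,3] shift through a chair transition state with the carbinol methyl group equatorial transfers the C–O stereocentre suprafacially to the quaternary C5 (R) and to C4, the E-alkene fixing their relative configuration (C14 and C15 cis in the later ring A).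

Step 7
Reactants: 12 2-{(3R)-3-methyl-4-oxo-3-[(2S,3E)-pent-3-en-2-yl]cyclohexyl}propan-2-yl acetate
Product: 13 2-{(5R)-5-methyl-4-oxo-5-[(2S,3E)-pent-3-en-2-yl]cyclohex-2-en-1-yl}propan-2-yl acetate
Conditions: IBX (2 equiv), DMSO/toluene, 75 °C
Reagents that add atoms: none
Why: IBX-mediated α,β-dehydrogenation of the ketone can only give the C8=C9 enone because C9 is the only α-carbon that bears hydrogen.

Step 8
Reactants: 13 2-{(5R)-5-methyl-4-oxo-5-[(2S,3E)-pent-3-en-2-yl]cyclohex-2-en-1-yl}propan-2-yl acetate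
Product: 14 2-{(5R)-4-hydroxy-5-methyl-5-[(2S,3E)-pent-3-en-2-yl]-4-(prop-2-en-1-yl)cyclohex-2-en-1-yl}propan-2-yl acetate (carbinol epimers)
Conditions: CH2=CHCH2MgBr (1.2 equiv), THF, −78 °C; aq NH4Cl
Reagents that add atoms: allylmagnesium bromide, C=CC[Mg]Br
Why: 1,2-Addition of the allyl Grignard reagent to the enone carbonyl brings in C1 and C2 (plus one carbon lost in step 10); the new carbinol centre is formed without control and is destroyed in step 9.

Step 9
Reactants: 14 2-{(5R)-4-hydroxy-5-methyl-5-[(2S,3E)-pent-3-en-2-yl]-4-(prop-2-en-1-yl)cyclohex-2-en-1-yl}propan-2-yl acetate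
Product: 15 2-{(5R)-5-methyl-2-oxo-5-[(2S,3E)-pent-3-en-2-yl]-4-(prop-2-en-1-yl)cyclohex-3-en-1-yl}propan-2-yl acetate
Conditions: pyridinium chlorochromate [C5H5NH][CrO3Cl] (2.5 equiv), Celite, CH2Cl2, 23 °C
Reagents that add atoms: pyridinium chlorochromate, [O-][Cr](=O)(=O)Cl.c1cc[nH+]cc1
Why: In this Babler–Dauben oxidative 1,3-transposition the tertiary allylic chromate ester should undergo a [3,3] shift to the secondary C8 chromate, which is oxidized to the ketone and leaves C9=C10 with C1 attached to C10.

Step 10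
Reactants: 15 2-{(5R)-5-methyl-2-oxo-5-[(2S,3E)-pent-3-en-2-yl]-4-(prop-2-en-1-yl)cyclohex-3-en-1-yl}propan-2-yl acetate
Product: 16 2-[(4aR,5S)-4a,5-dimethyl-2-oxo-2,3,4,4a,5,8-hexahydronaphthalen-3-yl]propan-2-yl acetate
Conditions: second-generation Grubbs catalyst RuCl2(=CHPh)(PCy3)(H2IMes) (5 mol %), CH2Cl2 (0.005 M), 40 °C
Reagents that add atoms: none
Why: Ring-closing olefin metathesis between the terminal allyl alkene and the 1,2-disubstituted side-chain alkene should close six-membered ring A (C2=C3) with loss of propene, leaving C4 and C5 untouched.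

Step 11
Reactants: 16 2-[(4aR,5S)-4a,5-dimethyl-2-oxo-2,3,4,4a,5,8-hexahydronaphthalen-3-yl]propan-2-yl acetate
Product: 17 2-[(4aR,5R,6S,7S)-6-bromo-7-hydroxy-4a,5-dimethyl-2-oxo-2,3,4,4a,5,6,7,8-octahydronaphthalen-3-yl]propan-2-yl acetate
Conditions: NBS, THF/H2O (3:1), 0 °C, dark
Reagents that add atoms: N-bromosuccinimide, O=C1CCC(=O)N1Br; water, O
Why: Bromohydrin formation on the only electron-rich alkene: the bromonium ion should form on the face opposite the C14 and C15 methyl groups and be opened anti by water at C2 (the carbon remote from C15), which puts C2–OH on the methyl face and C3–Br on the other face.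

Step 12
Reactants: 17 2-[(4aR,5R,6S,7S)-6-bromo-7-hydroxy-4a,5-dimethyl-2-oxo-2,3,4,4a,5,6,7,8-octahydronaphthalen-3-yl]propan-2-yl acetate
Product: 20 (4aR,5R,6S)-6-hydroxy-4a,5-dimethyl-3-(propan-2-ylidene)-4,4a,5,6-tetrahydronaphthalen-2(3H)-one, via epoxide acetate 18 (not isolated), via epoxy dienone 19 (not isolated)
Conditions: DBU (4 equiv), toluene, 23 to 60 °C
Reagents that add atoms: none
Why: Three base-induced events should follow one another: intramolecular SN2 closure of the bromohydrin to the epoxide on the methyl face (inversion at C3, which fixes the C3–O bond and hence 3S), E1cB loss of acetate to the C7=C11 isopropylidene, and γ-deprotonation at C1 with vinylogous β-elimination that opens the epoxide at C2 to give C1=C2 and the C3 hydroxyl.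

Step 13
Reactants: 21 (2S)-2-methylbutan-1-ol
Product: 22 (2S)-2-methylbutanal
Conditions: TEMPO (10 mol %), PhI(OAc)2, CH2Cl2, 0 to 23 °C; solution used directly
Reagents that add atoms: none
Why: TEMPO-catalysed oxidation of the primary alcohol stops at the aldehyde under non-basic conditions, so the α-stereocentre should not epimerize.

Step 14
Reactants: 22 (2S)-2-methylbutanal; 23 ethyl (2E)-4-(diethoxyphosphoryl)but-2-enoate
Product: 24 ethyl (2E,4E,6S)-6-methylocta-2,4-dienoate
Conditions: 23, LiN(SiMe3)2 (0.95 equiv), THF, −78 °C; then 22, −78 to 0 °C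
Reagents that add atoms: none
Why: Vinylogous Horner–Wadsworth–Emmons olefination with the lithiated phosphonocrotonate should give the (2E,4E)-dienoate, and the low temperature and absence of excess base keep the stereocentre intact.

Step 15
Reactants: 24 ethyl (2E,4E,6S)-6-methylocta-2,4-dienoate
Product: 25 (2E,4E,6S)-6-methylocta-2,4-dienoic acid
Conditions: LiOH, THF/MeOH/H2O, 23 °C; then 1 M HCl
Reagents that add atoms: lithium hydroxide, [Li+].[OH-]
Why: Saponification of the ethyl ester with hydroxide does not touch the stereocentre or the diene geometry.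

Step 16
Reactants: 25 (2E,4E,6S)-6-methylocta-2,4-dienoic acid; 20 (4aR,5R,6S)-6-hydroxy-4a,5-dimethyl-3-(propan-2-ylidene)-4,4a,5,6-tetrahydronaphthalen-2(3H)-one
Product: 27 (1R,2S,8aR)-1,8a-dimethyl-6-oxo-7-(propan-2-ylidene)-1,2,6,7,8,8a-hexahydronaphthalen-2-yl (2E,4E,6S)-6-methylocta-2,4-dienoate, via mixed anhydride 26 (not isolated)
Conditions: 25, 2,4,6-trichlorobenzoyl chloride, Et3N, THF, 23 °C; then 20, DMAP, toluene, 23 °C
Reagents that add atoms: none
Why: Yamaguchi esterification through the mixed anhydride should acylate the hindered secondary allylic alcohol with retention at C3 and without isomerizing the dienoate.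

**Compound list**

1 | 3-methylbut-3-en-2-one | CC(=O)C(C)=C | starting material
2 | tert-butyldimethyl[(3-methylbuta-1,3-dien-2-yl)oxy]silane | C=C(O[Si](C)(C)C(C)(C)C)C(C)=C | intermediate
3 | methyl prop-2-enoate (methyl acrylate) | C=CC(=O)OC | starting material
4 | methyl 4-[(tert-butyldimethylsilyl)oxy]-3-methylcyclohex-3-ene-1-carboxylate (racemic) | COC(=O)C1CCC(O[Si](C)(C)C(C)(C)C)=C(C)C1 | intermediate
5 | 2-{4-[(tert-butyldimethylsilyl)oxy]-3-methylcyclohex-3-en-1-yl}propan-2-ol (racemic) | CC(C)(O)C1CCC(O[Si](C)(C)C(C)(C)C)=C(C)C1 | intermediate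
6 | 4-(2-hydroxypropan-2-yl)-2-methylcyclohexan-1-one (stereoisomer mixture) | CC1CC(CCC1=O)C(C)(C)O | intermediate
7 | 2-(3-methyl-4-oxocyclohexyl)propan-2-yl acetate (stereoisomer mixture) | CC1CC(CCC1=O)C(C)(C)OC(C)=O | intermediate
8 | (3E)-pent-3-en-2-one | C/C=C/C(C)=O | starting material
9 | (2R,3E)-pent-3-en-2-ol | C/C=C/[C@@H](C)O | intermediate
10 | 2-(4,4-dimethoxy-3-methylcyclohexyl)propan-2-yl acetate (stereoisomer mixture) | CC1CC(CCC1(OC)OC)C(C)(C)OC(C)=O | intermediate
11 | 2-{3-methyl-4-[(2R,3E)-pent-3-en-2-yloxy]cyclohex-3-en-1-yl}propan-2-yl acetate (C7 epimers) | CC(=O)OC(C)(C)C1CCC(O[C@H](C)/C=C/C)=C(C)C1 | intermediate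
12 | 2-{(3R)-3-methyl-4-oxo-3-[(2S,3E)-pent-3-en-2-yl]cyclohexyl}propan-2-yl acetate (C7 epimers) | CC(=O)OC(C)(C)C1CCC(=O)[C@](C)(C1)[C@@H](C)/C=C/C | intermediate
13 | 2-{(5R)-5-methyl-4-oxo-5-[(2S,3E)-pent-3-en-2-yl]cyclohex-2-en-1-yl}propan-2-yl acetate (C7 epimers) | CC(=O)OC(C)(C)C1C=CC(=O)[C@](C)(C1)[C@@H](C)/C=C/C | intermediate
14 | 2-{(5R)-4-hydroxy-5-methyl-5-[(2S,3E)-pent-3-en-2-yl]-4-(prop-2-en-1-yl)cyclohex-2-en-1-yl}propan-2-yl acetate (epimers at C7 and at the carbinol) | CC(=O)OC(C)(C)C1C=CC(O)(CC=C)[C@](C)(C1)[C@@H](C)/C=C/C | intermediate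
15 | 2-{(5R)-5-methyl-2-oxo-5-[(2S,3E)-pent-3-en-2-yl]-4-(prop-2-en-1-yl)cyclohex-3-en-1-yl}propan-2-yl acetate (C7 epimers) | CC(=O)OC(C)(C)C1C[C@](C)([C@@H](C)/C=C/C)C(CC=C)=CC1=O | intermediate
16 | 2-[(4aR,5S)-4a,5-dimethyl-2-oxo-2,3,4,4a,5,8-hexahydronaphthalen-3-yl]propan-2-yl acetate (C7 epimers) | CC(=O)OC(C)(C)C1C[C@]2(C)[C@@H](C)C=CCC2=CC1=O | intermediate
17 | 2-[(4aR,5R,6S,7S)-6-bromo-7-hydroxy-4a,5-dimethyl-2-oxo-2,3,4,4a,5,6,7,8-octahydronaphthalen-3-yl]propan-2-yl acetate (C7 epimers) | CC(=O)OC(C)(C)C1C[C@]2(C)[C@@H](C)[C@H](Br)[C@@H](O)CC2=CC1=O | intermediate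
18 | 2-[(4aR,5R,6R,7S)-6,7-epoxy-4a,5-dimethyl-2-oxo-2,3,4,4a,5,6,7,8-octahydronaphthalen-3-yl]propan-2-yl acetate (epoxide on the face of the methyl groups; C7 epimers) | CC(=O)OC(C)(C)C1C[C@]2(C)[C@@H](C)[C@H]3O[C@H]3CC2=CC1=O | intermediate
19 | (4aR,5R,6R,7S)-6,7-epoxy-4a,5-dimethyl-3-(propan-2-ylidene)-4,4a,5,6,7,8-hexahydronaphthalen-2(3H)-one | CC(C)=C1C[C@]2(C)[C@@H](C)[C@H]3O[C@H]3CC2=CC1=O | intermediate
20 | (4aR,5R,6S)-6-hydroxy-4a,5-dimethyl-3-(propan-2-ylidene)-4,4a,5,6-tetrahydronaphthalen-2(3H)-one | O[C@H]1C=CC2=CC(=O)C(=C(C)C)C[C@]2(C)[C@H]1C | intermediate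
21 | (2S)-2-methylbutan-1-ol | CC[C@H](C)CO | starting material
22 | (2S)-2-methylbutanal | CC[C@H](C)C=O | intermediate
23 | ethyl (2E)-4-(diethoxyphosphoryl)but-2-enoate | CCOC(=O)/C=C/CP(=O)(OCC)OCC | starting material
24 | ethyl (2E,4E,6S)-6-methylocta-2,4-dienoate | CC[C@H](C)/C=C/C=C/C(=O)OCC | intermediate
25 | (2E,4E,6S)-6-methylocta-2,4-dienoic acid | CC[C@H](C)/C=C/C=C/C(=O)O | intermediate
26 | (2E,4E,6S)-6-methylocta-2,4-dienoic 2,4,6-trichlorobenzoic anhydride | CC[C@H](C)/C=C/C=C/C(=O)OC(=O)c1c(Cl)cc(Cl)cc1Cl | intermediate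
27 | (1R,2S,8aR)-1,8a-dimethyl-6-oxo-7-(propan-2-ylidene)-1,2,6,7,8,8a-hexahydronaphthalen-2-yl (2E,4E,6S)-6-methylocta-2,4-dienoate | CC[C@H](C)/C=C/C=C/C(=O)O[C@H]1C=CC2=CC(=O)C(=C(C)C)C[C@]2(C)[C@H]1C | target

**Step count and risks**

Total step count: 16. Longest linear sequence: 12 steps (steps 1–4, 6–12 and 16, from 3-methylbut-3-en-2-one).

Steps most likely to fail:

Step 6. The acid-mediated enol ether formation may go toward C9 instead of C5. The carbinol centre of 9 may scramble through a symmetric allyl cation before the rearrangement, and the tertiary acetate may be lost by acid-induced elimination. The fallback sets out from 7 and fixes the enol ether regiochemistry through a vinyl iodide under basic conditions. Tf2O with 2,6-di-tert-butyl-4-methylpyridine should give the more substituted enol triflate 2-(3-methyl-4-{[(trifluoromethyl)sulfonyl]oxy}cyclohex-3-en-1-yl)propan-2-yl acetate F1. Me3SnSnMe3, Pd(PPh3)4 and LiCl should convert it into the vinylstannane 2-[3-methyl-4-(trimethylstannyl)cyclohex-3-en-1-yl]propan-2-yl acetate F2, and I2 into the vinyl iodide 2-(4-iodo-3-methylcyclohex-3-en-1-yl)propan-2-yl acetate F3. CuI (cat.), 3,4,7,8-tetramethyl-1,10-phenanthroline, Cs2CO3 and 9 in o-xylene at 120 °C should then couple C–O to the enol ether 11, which rearranges in the same flask; the route is rejoined at 12.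

Step 9. The homoallylic tertiary chromate ester may fragment with loss of the allyl group, the skipped diene may move into conjugation under the acidic oxidant, and the doubly allylic C1 methylene may be oxidized further. The fallback sets out from 14: a 1,3-hydroxyl transposition catalysed by O3ReOSiPh3 should give the secondary allylic alcohol 2-{(5R)-2-hydroxy-5-methyl-5-[(2S,3E)-pent-3-en-2-yl]-4-(prop-2-en-1-yl)cyclohex-3-en-1-yl}propan-2-yl acetate F4, and MnO2 should oxidize it to 15, where the route is rejoined.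

Step 11. The bromonium ion may form on the wrong face, or the reagent may attack the enone or the allylic C1 position, which leaves step 12 without its substrate. The fallback sets out from 16. mCPBA should epoxidize C2=C3 from the face opposite the methyl groups to 2-[(4aR,5R,6S,7R)-6,7-epoxy-4a,5-dimethyl-2-oxo-2,3,4,4a,5,6,7,8-octahydronaphthalen-3-yl]propan-2-yl acetate F5. DBU (acetate loss and vinylogous epoxide opening) should give the C3 epimer of 20, (4aR,5R,6R)-6-hydroxy-4a,5-dimethyl-3-(propan-2-ylidene)-4,4a,5,6-tetrahydronaphthalen-2(3H)-one F6. A Mitsunobu esterification of F6 with acid 25 (PPh3, diisopropyl azodicarboxylate) inverts C3 and comes back to the route at 27.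

Further compounds
F1 | step 6 | 2-(3-methyl-4-{[(trifluoromethyl)sulfonyl]oxy}cyclohex-3-en-1-yl)propan-2-yl acetate | CC(=O)OC(C)(C)C1CCC(OS(=O)(=O)C(F)(F)F)=C(C)C1
F2 | step 6 | 2-[3-methyl-4-(trimethylstannyl)cyclohex-3-en-1-yl]propan-2-yl acetate | CC(=O)OC(C)(C)C1CCC([Sn](C)(C)C)=C(C)C1
F3 | step 6 | 2-(4-iodo-3-methylcyclohex-3-en-1-yl)propan-2-yl acetate | CC(=O)OC(C)(C)C1CCC(I)=C(C)C1
F4 | step 9 | 2-{(5R)-2-hydroxy-5-methyl-5-[(2S,3E)-pent-3-en-2-yl]-4-(prop-2-en-1-yl)cyclohex-3-en-1-yl}propan-2-yl acetate | CC(=O)OC(C)(C)C1C[C@](C)([C@@H](C)/C=C/C)C(CC=C)=CC1O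
F5 | step 11 | 2-[(4aR,5R,6S,7R)-6,7-epoxy-4a,5-dimethyl-2-oxo-2,3,4,4a,5,6,7,8-octahydronaphthalen-3-yl]propan-2-yl acetate | CC(=O)OC(C)(C)C1C[C@]2(C)[C@@H](C)[C@@H]3O[C@@H]3CC2=CC1=O
F6 | step 11 | (4aR,5R,6R)-6-hydroxy-4a,5-dimethyl-3-(propan-2-ylidene)-4,4a,5,6-tetrahydronaphthalen-2(3H)-one | O[C@@H]1C=CC2=CC(=O)C(=C(C)C)C[C@]2(C)[C@H]1C
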